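**Retrosynthetic overview** (germacrane numbering: ring C1–C10, lactone carbons C11–C13, C14 on C10, C15 on C4)

1. Target ⇐ desilylation, Mitsunobu esterification (inversion at C8) and hydride reduction of 15‑hydroxy‑8‑oxogermacra‑1(10),4‑dien‑12,6α‑olide.
2. That ten‑membered keto‑lactone ⇐ Grob (epoxy‑alcohol) fragmentation of the C5–C8 bond of a cyclobutanol (C5–C6–C7–C8) fused to an eight‑membered carbocycle (C8–C9–C10=C1–C2–C3–C4–C5), set off by opening of a temporary 8,12‑lactone; the eight‑membered ring takes in C6 and C7.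
3. Enabling feature: the C8 oxygen and the C15 oxygen are 1,3‑related across C5 (O–C8···C5=C4–C15–O), so C8–O can push and a C4/C15 oxirane can leave; the ring‑cis C1=C10 bond fits an eight‑membered ring, the ring‑trans C4=C5 bond is only born in the fragmentation.
4. Tricyclic precursor ⇐ intramolecular enone–alkene [2+2] photocycloaddition of an enol ester (cyclobutane and 8,12‑lactone at once), then methylenation, C11 epimerisation and OH‑directed epoxidation; enol ester ⇐ 3‑chlorocyclooctadienone + (R)‑2‑methyl‑4‑borylbut‑3‑enoic acid.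
5. Ring order: cyclobutanone → eight‑membered ring (oxy‑Cope, 4 → 8) → cyclobutane + γ‑lactone (hν) → oxirane → ten‑membered ring + 6,12‑lactone (key step).

Key step: step 15

Assumption: (4S)‑4‑methyloxolan‑2‑one, (4R)‑4‑benzyloxazolidin‑2‑one and vinylboronic acid pinacol ester are taken as catalogue compounds; the photocycloaddition is assumed to place the C11 methyl group exo, which is why the (R)‑acid is used and C11 is inverted in step 13.

**Step 1**
Reactants: 1 cyclopropyl phenyl sulfide; 2 methacrolein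
Product: 4 (±)-2-methyl-1-[1-(phenylsulfanyl)cyclopropyl]prop-2-en-1-ol, via 1-lithio-1-(phenylsulfanyl)cyclopropane 3 (not isolated)
Conditions: n‑BuLi, THF, 0 °C; then 2, −78 °C; aq NH4Cl
Reagents that add atoms: none
Why: α‑Lithiation of the cyclopropyl sulfide and 1,2‑addition to the enal (first stage of the Trost cyclobutanone annulation); the carbinol centre is racemic and is destroyed later.

**Step 2**
Reactants: 4 (±)-2-methyl-1-[1-(phenylsulfanyl)cyclopropyl]prop-2-en-1-ol
Product: 5 (±)-2-(prop-1-en-2-yl)cyclobutan-1-one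
Conditions: TsOH·H2O (cat.), wet benzene, reflux
Reagents that add atoms: water (O)
Why: Acid‑catalysed cyclopropylcarbinyl → cyclobutyl ring enlargement of the allylic cation to a sulfur‑stabilised cation and hydrolysis gives the 2‑alkenylcyclobutanone (Trost cyclobutanone synthesis).

**Step 3**
Reactants: 5 (±)-2-(prop-1-en-2-yl)cyclobutan-1-one
Product: 6 1-(chloroethynyl)-2-(prop-1-en-2-yl)cyclobutan-1-ol
Conditions: (E)‑ClCH=CHCl, MeLi (2 equiv), Et2O, 0 °C; then 5, −78 °C → rt; aq NH4Cl
Reagents that add atoms: (E)-1,2-dichloroethene (Cl/C=C/Cl), used as lithium chloroacetylide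
Why: 1,2‑Addition of lithium chloroacetylide to the ketone (acetylide addition); both diastereomers are carried on because the next step is expected to converge them.

**Step 4**
Reactants: 6 1-(chloroethynyl)-2-(prop-1-en-2-yl)cyclobutan-1-ol
Product: 8 (2E,5Z)-3-chloro-5-methylcycloocta-2,5-dien-1-one, via potassium allenolate 7 (not isolated)
Conditions: KH, 18‑crown‑6, THF, 0 °C → rt; aq NH4Cl
Reagents that add atoms: none
Why: Strain‑driven anionic oxy‑Cope rearrangement of the 1‑alkynyl‑2‑alkenylcyclobutanolate (4 → 8; the trans isomer can reach the same allenolate by fragmentation–Michael recombination), with the ring forcing the C1=C10 bond cis and C‑protonation giving the β‑chloroenone.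

**Step 5**
Reactants: 9 (4R)-4-benzyl-1,3-oxazolidin-2-one; 10 (2E)-but-2-enoyl chloride
Product: 11 (4R)-4-benzyl-3-[(2E)-but-2-enoyl]-1,3-oxazolidin-2-one
Conditions: n‑BuLi, THF, −78 °C; then 10
Reagents that add atoms: none
Why: N‑Acylation of the lithiated Evans auxiliary.

**Step 6**
Reactants: 11 (4R)-4-benzyl-3-[(2E)-but-2-enoyl]-1,3-oxazolidin-2-one
Product: 13 (4R)-4-benzyl-3-[(2R)-2-methylbut-3-enoyl]-1,3-oxazolidin-2-one, via sodium (Z)-dienolate 12 (not isolated)
Conditions: NaHMDS, THF, −78 °C; MeI, −78 → −40 °C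
Reagents that add atoms: iodomethane (CI)
Why: Evans deconjugative α‑alkylation: the chelated Z‑dienolate is methylated at Cα on the face away from the benzyl group, which should set the (R) centre that becomes C11.

**Step 7**
Reactants: 13 (4R)-4-benzyl-3-[(2R)-2-methylbut-3-enoyl]-1,3-oxazolidin-2-one
Product: 15 (2R)-2-methylbut-3-enoic acid, via lithium peroxycarboxylate 14 (not isolated)
Conditions: LiOH, H2O2, THF/H2O, 0 °C; Na2SO3; HCl to pH 3
Reagents that add atoms: hydrogen peroxide (OO), as LiOOH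
Why: Hydroperoxide cleavage of the exocyclic imide carbonyl (Evans LiOOH hydrolysis) at 0 °C, which should leave the α‑centre untouched.

**Step 8**
Reactants: 15 (2R)-2-methylbut-3-enoic acid
Product: 16 (2R,3E)-2-methyl-4-(4,4,5,5-tetramethyl-1,3,2-dioxaborolan-2-yl)but-3-enoic acid
Conditions: vinyl‑Bpin (3 equiv), Grubbs II (5 mol %), 1,4‑benzoquinone (10 mol %), CH2Cl2, 40 °C
Reagents that add atoms: 2-ethenyl-4,4,5,5-tetramethyl-1,3,2-dioxaborolane (C=CB1OC(C)(C)C(C)(C)O1)
Why: E‑selective olefin cross‑metathesis with a vinylboronate puts a masked hydroxyl on the future C6; benzoquinone suppresses Ru–H isomerisation of the allylic stereocentre.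

**Step 9**
Reactants: 8 (2E,5Z)-3-chloro-5-methylcycloocta-2,5-dien-1-one; 16 (2R,3E)-2-methyl-4-(4,4,5,5-tetramethyl-1,3,2-dioxaborolan-2-yl)but-3-enoic acid
Product: 17 (1E,6Z)-7-methyl-3-oxocycloocta-1,6-dien-1-yl (2R,3E)-2-methyl-4-(pinacolboryl)but-3-enoate
Conditions: Et3N, MeCN, 0 °C → rt
Reagents that add atoms: none
Why: Addition–elimination of the carboxylate at the β‑carbon of the β‑chloroenone (vinylogous acyl substitution) gives the enol ester with the oxygen on C8 only, a regiochemistry that acylation of the free 1,3‑dione could not give.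

**Step 10**
Reactants: 17 (1E,6Z)-7-methyl-3-oxocycloocta-1,6-dien-1-yl (2R,3E)-2-methyl-4-(pinacolboryl)but-3-enoate
Product: 18 (11R)-6α-(pinacolboryl)-4-oxo-5βH-5,8-cyclogermacr-1(10)Z-en-12,8β-olide
Conditions: hν (350–366 nm, Pyrex), degassed CH2Cl2 (5 mM), 0 °C
Reagents that add atoms: none
Why: Intramolecular enone–alkene [2+2] photocycloaddition of a 3‑acyloxy‑enone with a three‑atom tether (rule of five: C8–C7 closes the γ‑lactone, C5–C6 the cyclobutane, so only the straight adduct is expected); both ring fusions should be cis, the E‑alkene puts boron anti to C11, and the C11 centre should steer the tether to the enone face that leaves its methyl exo, which fixes C6 and C7 in the sense of the target.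

**Step 11**
Reactants: 18 (11R)-6α-(pinacolboryl)-4-oxo-5βH-5,8-cyclogermacr-1(10)Z-en-12,8β-olide
Product: 19 (11R)-6α-(pinacolboryl)-5βH-5,8-cyclogermacra-1(10)Z,4(15)-dien-12,8β-olide
Conditions: CH2Br2, Zn, TiCl4, THF/CH2Cl2, 0 °C → rt
Reagents that add atoms: dibromomethane (BrCBr)
Why: Takai–Lombardo methylenation is non‑basic and selective for the ketone over the lactone, and removing the C4 carbonyl also shuts off premature retro‑aldol (de Mayo) opening.

**Step 12**
Reactants: 19 (11R)-6α-(pinacolboryl)-5βH-5,8-cyclogermacra-1(10)Z,4(15)-dien-12,8β-olide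
Product: 20 (11R)-6α-hydroxy-5βH-5,8-cyclogermacra-1(10)Z,4(15)-dien-12,8β-olide
Conditions: NaBO3·4H2O, THF/H2O, rt
Reagents that add atoms: sodium perborate ([Na+].[O-]OB=O)
Why: Oxidation of the C–B bond with retention of configuration gives the 6α‑hydroxyl (boronate oxidation).

**Step 13**
Reactants: 20 (11R)-6α-hydroxy-5βH-5,8-cyclogermacra-1(10)Z,4(15)-dien-12,8β-olide
Product: 22 (11S)-6α-hydroxy-5βH-5,8-cyclogermacra-1(10)Z,4(15)-dien-12,8β-olide, via dilithium alkoxide-enolate 21 (not isolated)
Conditions: LDA (2.3 equiv), THF, −78 °C; AcOH/THF, −78 °C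
Reagents that add atoms: none
Why: Lactone enolate formation and kinetic protonation from the convex (exo) face of the cis‑fused 2‑oxabicyclo[3.2.0]heptanone should turn the exo‑methyl (11R) into the endo‑methyl (11S) epimer that the target needs.

**Step 14**
Reactants: 22 (11S)-6α-hydroxy-5βH-5,8-cyclogermacra-1(10)Z,4(15)-dien-12,8β-olide
Product: 23 (11S)-4,15-epoxy-6α-hydroxy-5βH-5,8-cyclogermacr-1(10)Z-en-12,8β-olide
Conditions: VO(acac)2 (5 mol %), t‑BuOOH, CH2Cl2, 0 °C → rt
Reagents that add atoms: tert-butyl hydroperoxide (CC(C)(C)OO)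
Why: Vanadium‑catalysed hydroxyl‑directed epoxidation: the C6 hydroxyl is homoallylic to the exocyclic C4=C15 bond only, so the ring alkene is spared, and oxygen should arrive syn to O6 on the outer face of C4, anti to C8, the configuration that fragments to the ring‑trans alkene.

**Step 15**
Reactants: 23 (11S)-4,15-epoxy-6α-hydroxy-5βH-5,8-cyclogermacr-1(10)Z-en-12,8β-olide
Product: 26 (11S)-15-hydroxy-8-oxogermacra-1(10)Z,4Z-dien-12,6α-olide, via titanium alkoxide of ring-opened isopropyl ester 24 (not isolated), via ring-expanded keto ester 25 (not isolated)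
Conditions: Ti(OiPr)4 (2 equiv), i‑PrOH (3 equiv), toluene, 23 → 60 °C; aq Rochelle salt
Reagents that add atoms: none
Why: Titanate‑mediated transesterification opens the strained cis‑fused 8,12‑lactone to the isopropyl ester and frees the C8 titanium alkoxide of the bicyclo[6.2.0]decane; this alkoxide is 1,3‑related to the titanium‑activated C4/C15 oxirane, so the C5–C8 σ‑bond shared by cyclobutane and eight‑membered ring breaks in a Grob fragmentation, giving the C8 ketone, the C4=C5 bond and the C15 alkoxide, and the eight‑membered carbocycle becomes the ten‑membered one by taking in C6 and C7. The closest known reaction types are the Ti(OiPr)4‑promoted epoxy‑alcohol fragmentation used for bridged medium rings and the retro‑aldol opening of de Mayo cyclobutanols. The only ring closed is the γ‑lactone, by 5‑exo‑trig acyl transfer from the isopropyl ester to the C6 alkoxide, which becomes possible only once the cyclobutane is gone because O6 and C11 are trans. No new stereocentre forms; C6, C7 and C11 are carried over, and the alkene geometry is set stereospecifically by the antiperiplanar C4–O/C5–C8 arrangement, which the C4 configuration allows only in the conformer with C3 anti to C6 (ring‑trans alkene, C15 syn to C6). The step needs cleavage of C5–C8 and not of C7–C8 or C8–C9, which is secured because only C5 carries the β‑leaving group and because both cyclobutane and oxirane strain are released. Retro‑aldol of the C6 aldolate should be outrun by lactonisation under the non‑basic titanium conditions, which should also spare the β,γ‑unsaturated ketone from conjugation.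

**Step 16**
Reactants: 26 (11S)-15-hydroxy-8-oxogermacra-1(10)Z,4Z-dien-12,6α-olide
Product: 27 (11S)-15-(tert-butyldimethylsilyloxy)-8-oxogermacra-1(10)Z,4Z-dien-12,6α-olide
Conditions: TBSCl, imidazole, CH2Cl2, 0 °C
Reagents that add atoms: tert-butyl(chloro)dimethylsilane (CC(C)(C)[Si](C)(C)Cl)
Why: Silylation of the only free (primary allylic) hydroxyl so that C8 can later be esterified selectively.

**Step 17**
Reactants: 27 (11S)-15-(tert-butyldimethylsilyloxy)-8-oxogermacra-1(10)Z,4Z-dien-12,6α-olide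
Product: 28 (11S)-15-(tert-butyldimethylsilyloxy)-8β-hydroxygermacra-1(10)Z,4Z-dien-12,6α-olide
Conditions: L‑Selectride, THF, −78 °C; aq NH4Cl
Reagents that add atoms: none
Why: Bulky hydride should add to the C8 carbonyl anti to the adjacent C7–C11 branch (1,2‑induction, as in 2‑alkylcycloalkanones), giving the 8β‑alcohol; at −78 °C the lactone and the β‑acyloxy ketone array should survive.

**Step 18**
Reactants: 29 (4S)-4-methyloxolan-2-one
Product: 30 potassium (3S)-4-hydroxy-3-methylbutanoate
Conditions: KOH (1.0 equiv), MeOH/H2O, rt; evaporate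
Reagents that add atoms: potassium hydroxide ([K+].[OH-])
Why: Saponification of the γ‑lactone; the stereocentre is not involved.

**Step 19**
Reactants: 30 potassium (3S)-4-hydroxy-3-methylbutanoate
Product: 32 (3S)-4-(tert-butyldimethylsilyloxy)-3-methylbutanoic acid, via bis-silyl ester 31 (not isolated)
Conditions: TBSCl (2.5 equiv), imidazole, DMF, rt; then K2CO3, MeOH/H2O; pH 4
Reagents that add atoms: tert-butyl(chloro)dimethylsilane (CC(C)(C)[Si](C)(C)Cl)
Why: Bis‑silylation followed by selective cleavage of the labile silyl ester gives the O‑protected acid and prevents relactonisation.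

**Step 20**
Reactants: 28 (11S)-15-(tert-butyldimethylsilyloxy)-8β-hydroxygermacra-1(10)Z,4Z-dien-12,6α-olide; 32 (3S)-4-(tert-butyldimethylsilyloxy)-3-methylbutanoic acid
Product: 33 (11S)-15-(tert-butyldimethylsilyloxy)-8α-[(3S)-4-(tert-butyldimethylsilyloxy)-3-methylbutanoyloxy]germacra-1(10)Z,4Z-dien-12,6α-olide
Conditions: PPh3, DIAD, toluene, 0 °C → rt
Reagents that add atoms: none
Why: Mitsunobu esterification replaces the activated 8β‑oxygen by the carboxylate with inversion, which sets the 8α (8S) acyloxy centre.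

**Step 21**
Reactants: 33 (11S)-15-(tert-butyldimethylsilyloxy)-8α-[(3S)-4-(tert-butyldimethylsilyloxy)-3-methylbutanoyloxy]germacra-1(10)Z,4Z-dien-12,6α-olide
Product: 34 (11S)-15-hydroxy-8α-[(3S)-4-hydroxy-3-methylbutanoyloxy]germacra-1(10)Z,4Z-dien-12,6α-olide
Conditions: HF·pyridine, pyridine/THF, 0 °C
Reagents that add atoms: none
Why: Buffered fluoride desilylation frees both primary hydroxyls under conditions that should not relactonise the γ‑hydroxy ester or isomerise the 1,5‑diene.

**Compound list**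

1 | cyclopropyl phenyl sulfide | C1CC1Sc1ccccc1 | starting material
2 | methacrolein (2-methylprop-2-enal) | CC(=C)C=O | starting material
3 | 1-lithio-1-(phenylsulfanyl)cyclopropane | [Li]C1(Sc2ccccc2)CC1 | intermediate (not isolated)
4 | (±)-2-methyl-1-[1-(phenylsulfanyl)cyclopropyl]prop-2-en-1-ol | CC(=C)C(O)C1(Sc2ccccc2)CC1 | intermediate
5 | (±)-2-(prop-1-en-2-yl)cyclobutan-1-one | CC(=C)C1CCC1=O | intermediate
6 | 1-(chloroethynyl)-2-(prop-1-en-2-yl)cyclobutan-1-ol (racemic, both diastereomers) | CC(=C)C1CCC1(O)C#CCl | intermediate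
7 | potassium (5Z)-3-chloro-5-methylcycloocta-1,2,5-trien-1-olate | [K+].[O-]C1=C=C(Cl)C/C(C)=C\CC1 | intermediate (not isolated)
8 | (2E,5Z)-3-chloro-5-methylcycloocta-2,5-dien-1-one (ring C4(=O)–C5=C8(Cl)–C9–C10(Me)=C1–C2–C3) | O=C1/C=C(Cl)\C/C(C)=C\CC1 | intermediate
9 | (4R)-4-benzyl-1,3-oxazolidin-2-one | O=C1N[C@H](Cc2ccccc2)CO1 | starting material
10 | (2E)-but-2-enoyl chloride | C/C=C/C(Cl)=O | starting material
11 | (4R)-4-benzyl-3-[(2E)-but-2-enoyl]-1,3-oxazolidin-2-one | C/C=C/C(=O)N1C(=O)OC[C@H]1Cc1ccccc1 | intermediate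
12 | sodium (Z)-dienolate of 11 | C=C/C=C(\[O-])N1C(=O)OC[C@H]1Cc1ccccc1.[Na+] | intermediate (not isolated)
13 | (4R)-4-benzyl-3-[(2R)-2-methylbut-3-enoyl]-1,3-oxazolidin-2-one | C=C[C@@H](C)C(=O)N1C(=O)OC[C@H]1Cc1ccccc1 | intermediate
14 | lithium (2R)-2-methylbut-3-eneperoxoate | C=C[C@@H](C)C(=O)O[O-].[Li+] | intermediate (not isolated)
15 | (2R)-2-methylbut-3-enoic acid | C=C[C@@H](C)C(=O)O | intermediate
16 | (2R,3E)-2-methyl-4-(4,4,5,5-tetramethyl-1,3,2-dioxaborolan-2-yl)but-3-enoic acid | C[C@H](/C=C/B1OC(C)(C)C(C)(C)O1)C(=O)O | intermediate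
17 | (1E,6Z)-7-methyl-3-oxocycloocta-1,6-dien-1-yl (2R,3E)-2-methyl-4-(pinacolboryl)but-3-enoate (enol ester on C8) | O=C1/C=C(OC(=O)[C@H](C)/C=C/B2OC(C)(C)C(C)(C)O2)\C/C(C)=C\CC1 | intermediate
18 | (11R)-6α-(pinacolboryl)-4-oxo-5βH-5,8-cyclogermacr-1(10)Z-en-12,8β-olide (cyclobutane C5–C6–C7–C8 cis-fused to the eight-membered ring and to the γ-lactone; boron anti to C11; 11-methyl exo, cis to H-7) | O=C1CC/C=C(C)\C[C@]23OC(=O)[C@H](C)[C@H]2[C@H](B4OC(C)(C)C(C)(C)O4)[C@H]13 | intermediate
19 | (11R)-6α-(pinacolboryl)-5βH-5,8-cyclogermacra-1(10)Z,4(15)-dien-12,8β-olide | C=C1CC/C=C(C)\C[C@]23OC(=O)[C@H](C)[C@H]2[C@H](B4OC(C)(C)C(C)(C)O4)[C@H]13 | intermediate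
20 | (11R)-6α-hydroxy-5βH-5,8-cyclogermacra-1(10)Z,4(15)-dien-12,8β-olide | C=C1CC/C=C(C)\C[C@]23OC(=O)[C@H](C)[C@H]2[C@H](O)[C@H]13 | intermediate
21 | dilithium C6-alkoxide / lactone enolate of 20 | C=C1CC/C=C(C)\C[C@]23OC([O-])=C(C)[C@H]2[C@H]([O-])[C@H]13.[Li+].[Li+] | intermediate (not isolated)
22 | (11S)-6α-hydroxy-5βH-5,8-cyclogermacra-1(10)Z,4(15)-dien-12,8β-olide (11-methyl endo, cis to C6) | C=C1CC/C=C(C)\C[C@]23OC(=O)[C@@H](C)[C@H]2[C@H](O)[C@H]13 | intermediate
23 | (11S)-4,15-epoxy-6α-hydroxy-5βH-5,8-cyclogermacr-1(10)Z-en-12,8β-olide (oxirane oxygen on the face of C4 remote from C8) | [C@@]12(CO1)CC/C=C(C)\C[C@]34OC(=O)[C@@H](C)[C@H]3[C@H](O)[C@H]24 | intermediate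
24 | isopropyl (11S)-4,15-epoxy-6α,8β-dihydroxy-5βH-5,8-cyclogermacr-1(10)Z-en-12-oate, present as its C8 titanium alkoxide (drawn as the alcohol) | [C@@]12(CO1)CC/C=C(C)\C[C@]3(O)[C@@H]([C@H](C)C(=O)OC(C)C)[C@H](O)[C@H]23 | intermediate (not isolated)
25 | isopropyl (11S)-6α,15-dihydroxy-8-oxogermacra-1(10)Z,4Z-dien-12-oate (C4=C5 ring-trans) | C/C1=C/CC/C(CO)=C/[C@@H](O)[C@H]([C@H](C)C(=O)OC(C)C)C(=O)C1 | intermediate (not isolated)
26 | (11S)-15-hydroxy-8-oxogermacra-1(10)Z,4Z-dien-12,6α-olide (trans-fused lactone, H-6β, H-7α; C4=C5 ring-trans) | C/C1=C/CC/C(CO)=C/[C@H]2OC(=O)[C@@H](C)[C@@H]2C(=O)C1 | intermediate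
27 | 15-O-TBS ether of 26 | C/C1=C/CC/C(CO[Si](C)(C)C(C)(C)C)=C/[C@H]2OC(=O)[C@@H](C)[C@@H]2C(=O)C1 | intermediate
28 | (11S)-15-(tert-butyldimethylsilyloxy)-8β-hydroxygermacra-1(10)Z,4Z-dien-12,6α-olide (8-OH cis to C11) | C/C1=C/CC/C(CO[Si](C)(C)C(C)(C)C)=C/[C@H]2OC(=O)[C@@H](C)[C@@H]2[C@H](O)C1 | intermediate
29 | (4S)-4-methyloxolan-2-one | C[C@@H]1COC(=O)C1 | starting material
30 | potassium (3S)-4-hydroxy-3-methylbutanoate | C[C@H](CO)CC(=O)[O-].[K+] | intermediate
31 | tert-butyldimethylsilyl (3S)-4-(tert-butyldimethylsilyloxy)-3-methylbutanoate | C[C@H](CO[Si](C)(C)C(C)(C)C)CC(=O)O[Si](C)(C)C(C)(C)C | intermediate (not isolated)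
32 | (3S)-4-(tert-butyldimethylsilyloxy)-3-methylbutanoic acid | C[C@H](CO[Si](C)(C)C(C)(C)C)CC(=O)O | intermediate
33 | bis-TBS ether of the target (8α-ester) | C/C1=C/CC/C(CO[Si](C)(C)C(C)(C)C)=C/[C@H]2OC(=O)[C@@H](C)[C@@H]2[C@@H](OC(=O)C[C@H](C)CO[Si](C)(C)C(C)(C)C)C1 | intermediate
34 | (6R,7R,8S,11S)-15-hydroxy-8α-[(3S)-4-hydroxy-3-methylbutanoyloxy]germacra-1(10)Z,4Z-dien-12,6α-olide (CNP0160815.1) | C/C1=C/CC/C(CO)=C/[C@H]2OC(=O)[C@@H](C)[C@@H]2[C@@H](OC(=O)C[C@H](C)CO)C1 | target

**Step count and risks**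

Total steps: 21. Longest linear sequence: 15 steps (steps 1–4, 9–17, 20, 21; the branch through steps 5–8 is equally long).

Step 15. What may go wrong: the lactone may fail to open under titanate catalysis, or the free C6 aldolate may be lost by retro‑aldol or β‑elimination before it lactonises. Fallback: a stepwise anionic fragmentation with the C6 oxygen protected, setting out from 23. Silylation (TBSCl, imidazole) should give the 6‑O‑TBS ether of 23 F1. Brief treatment with K2CO3 in MeOH at 0 °C should open the lactone to the potassium alkoxide, which fragments to methyl (11S)-6α-(tert-butyldimethylsilyloxy)-15-hydroxy-8-oxogermacra-1(10)Z,4Z-dien-12-oate F2. HF·pyridine then removes the silyl ether and the hydroxy ester lactonises, which returns to the route at 26.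

Step 14. What may go wrong: oxygen may be delivered to the other face of the exocyclic alkene, giving the C4 epimer that would fragment to the ring‑cis alkene.

Step 17. What may go wrong: poor or reversed facial selectivity in hydride delivery, so that the 8α‑alcohol forms and Mitsunobu inversion would give the wrong ester. Fallback: esterify with retention instead of inversion, setting out from 27. Luche reduction (NaBH4, CeCl3·7H2O, MeOH, −78 °C) or chromatographic separation should give (11S)-15-(tert-butyldimethylsilyloxy)-8α-hydroxygermacra-1(10)Z,4Z-dien-12,6α-olide F3. Steglich esterification with 32 (DCC, DMAP, CH2Cl2) then returns to the route at 33.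

**Further compounds**

F1 | step 15 | 6-O-TBS ether of 23 | [C@@]12(CO1)CC/C=C(C)\C[C@]34OC(=O)[C@@H](C)[C@H]3[C@H](O[Si](C)(C)C(C)(C)C)[C@H]24
F2 | step 15 | methyl (11S)-6α-(tert-butyldimethylsilyloxy)-15-hydroxy-8-oxogermacra-1(10)Z,4Z-dien-12-oate | C/C1=C/CC/C(CO)=C/[C@@H](O[Si](C)(C)C(C)(C)C)[C@H]([C@H](C)C(=O)OC)C(=O)C1
F3 | step 17 | (11S)-15-(tert-butyldimethylsilyloxy)-8α-hydroxygermacra-1(10)Z,4Z-dien-12,6α-olide | C/C1=C/CC/C(CO[Si](C)(C)C(C)(C)C)=C/[C@H]2OC(=O)[C@@H](C)[C@@H]2[C@@H](O)C1
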